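(The numbers in the tables stem from a simulated flask on assumed constants.)

I started from a constant that these runs let me read by hand and then carry to a flask not yet run.

the same everywhere: electrophile 0.10 M

|  | nucleophile | solid base | protic impurity | remark | time |
|---|---|---|---|---|---|
| noon | 0.24 M | 0.15 M | 0.030 M | run made earlier |  |
| spring | 0.37 M | 0.15 M | 0.030 M | run made earlier |  |
| summer | 0.55 M | 0.15 M | 0.030 M | run made earlier |  |
| Sunday's | 0.250 M | 0.150 M | 0.0300 M |  | 3.0 d |
| Saturday's | 0.380 M | 0.150 M | 0.0300 M |  | 3.0 d |
| Friday's | 0.560 M | 0.150 M | 0.0300 M |  | 3.0 d |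

- noon (time / h: electrophile / %, product / %): 5.00: 86, 16; 12.0: 75, 31; 25.0: 51, 55; 40.0: 36, 66; 48.0: 30, 69
- spring (time / h: electrophile / %, product / %): 5.00: 79, 22; 12.0: 57, 39; 25.0: 34, 69; 40.0: 23, 81; 48.0: 13, 87
- summer (time / h: electrophile / %, product / %): 4.00: 75, 25; 8.00: 59, 43; 15.0: 41, 59; 25.0: 21, 80; 48.0: 8, 93

(readings scatter by 2 percentage points)

- solid, in amounts per volume of the solution: solid base
- at the start none of the solid base is in solution

* part of the electrophile that has reacted at the end, Sunday's
* part of the electrophile that has reacted at the end, Saturday's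
* part of the electrophile that has reacted at the end, Friday's
* what raising the concentration of nucleophile from its lowest to its highest value here does to the part of the electrophile that has reacted (changes below 5 percentage points count as none) (it rises / no change / it falls)

I worked with f, the fraction of the electrophile left, and assumed that each nucleophile takes one electrophile at a rate proportional to both concentrations. Then c(nucleophile) = c(nucleophile, charged) − c(electrophile, charged)·(1 − f), and integrating gives

k = ln[ (c(nucleophile) / c(nucleophile, charged)) / f ] / [ (c(nucleophile, charged) − c(electrophile, charged))·t ]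

The noon run's 30% at 48.0 h gave 3.55 × 10⁻⁵ M⁻¹ s⁻¹, and the spring run's 13% at 48.0 h gave 3.80 × 10⁻⁵ M⁻¹ s⁻¹. For the summer run I took 21% at 25.0 h, which gave 3.47 × 10⁻⁵ M⁻¹ s⁻¹, and I left aside its last reading, 8%, which stands against a scatter of 2 percentage points. Their mean is the read second-order constant, 3.61 × 10⁻⁵ M⁻¹ s⁻¹.

Two extremes bracket Sunday's flask. If the nucleophile stayed at its charge (pseudo-first-order), then

f = exp(−k·c(nucleophile, charged)·t) = 9.66%

If it stood from the start at what remains once the electrophile is gone, then

f = exp(−k·(c(nucleophile, charged) − c(electrophile, charged))·t) = 24.6%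

On that assumption the nucleophile lies between these two, so f must too. The integrated law puts it there:

f = (c(nucleophile, charged) − c(electrophile, charged)) / [ c(nucleophile, charged)·exp(k·(c(nucleophile, charged) − c(electrophile, charged))·t) − c(electrophile, charged) ]

This put f at 16.4% for Sunday's flask, more than the first extreme and less than the second, at 5.48% for Saturday's and at 1.12% for Friday's. So I expected the reacted part to rise by 15 points from Sunday's to Friday's.

The forecast, which found that “The integrated second-order law, allowing for nucleophile consumption, fits all three runs”, gave 83%, 94% and 98.7%, and said of the reacted part: it rises.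

The flasks gave 83.5%, 94.2% and 98.8%: it rises, by 15 points.

    electrophile + nucleophile → acid set free + product (k = 3.66 × 10⁻⁵ M⁻¹ s⁻¹)
    nucleophile + acid set free ⇌ protonated nucleophile, settled at all times (K = 44.4 M⁻¹)
    acid set free + free base ⇌ salt of the base, settled at all times (K = 54000 M⁻¹)
    acid set free → by-product carried off (k = 2.51 × 10⁻⁵ s⁻¹)
    solid base ⇌ free base, rate k5*(cs5 - [free base]) while solid is left; crystals form when [free base] > cs5 (solubility = 9.90 mM, k = 4.98 × 10⁻⁵ s⁻¹)
    protic impurity + free base → quenched reagent (k = 2.15 × 10⁻⁴ M⁻¹ s⁻¹)

Sunday's flask had not come to rest at 3.0 d: it still held 17% of its electrophile, against my 16.4%. Carrying k to 12 d gave f = 0.220%, and the neighbouring reading of Sunday's flask at that time holds 0.22% of its electrophile. At ten times the time, 30.0 d, the reacted part of Sunday's electrophile reached >99.9%, the nucleophile fell from 66% to 59.6%, and the solid base fell from 40.1% to 16.5%. Over the same stretch, Sunday's quenched reagent rose from 0.00453 M to 0.0298 M, and its protic impurity fell from 85% to 0.690%.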